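**Charges.** Here are the flasks, the readings and the questions.

| flask | starting material | partner | second substrate | remark | time |
|---|---|---|---|---|---|
| alpha | 0.13 M | 0.22 M | 0.40 M | run made earlier |  |
| gamma | 0.30 M | 0.22 M | 0.40 M | run made earlier |  |
| flask | 0.20 M | 0.220 M | 0.400 M |  | 5.0 d |

- alpha (time / d: target / %, starting material / %): 0.0556: 12.4, 85.8; 0.250: 10.9, 86.0; 1.25: 8.3, 85.2; 6.00: 5.6, 75.0
- gamma (time / d: target / %, starting material / %): 0.0556: 11.3, 87.1; 0.250: 9.8, 88.2; 1.25: 7.0, 87.5; 6.00: 5.0, 81.8

(readings scatter by 0.3 percentage points)

- the numbers in the tables scatter by 0.3 percentage points (one standard deviation)
- candidate steps: starting material + partner <-> target; second substrate + partner <-> second product; target <-> isomer of the product; partner + target -> over-reaction product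

* the best time, 5.0 d at the latest, for target
* the amount of target, in percent of the starting material charged, at that time

**Leftover first.** Take what is left of the starting material at the first reading of the alpha run, 85.8%, and read the rates beside it: target has climbed at an average 2.23 /d of the charge, then falls at 0.0772 /d, so the climb is far steeper than the fall. Note how that fall slows, by a factor 2.97 over the next interval and 13.6 by the last, so the late readings drift while the early top holds the prize.

**Partner yield.** Compare the gamma run: 2.31 times the starting material gives 11.3% of its charge at the first reading against 12.4% in the alpha run, both runs holding 0.22 M of partner. Carry the partner yield, the first-reading target interpolated to this charge and divided by the partner charged, 0.543 /M; my own figure for the flask at that first reading is therefore 11.9%.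

**The forecast.** It says 12.2% at 0.05 d, above my figure: “So the maximum is very early, at or before the first sampled time.”

**The flask.** The flask tops at 12.9% after 0.0965 d, twice the forecast's time.

    starting material + partner ⇌ target (K = 1.70 /M, k = 0.0164 /M/min)
    second substrate + partner ⇌ second product (K = 8.65 /M, k = 0.0164 /M/min)
    target ⇌ isomer of the product (K = 0.100, k = 0.0114 /min)
    partner + target → over-reaction product (k = 0.00519 /M/min)

By forward rates, the second substrate takes partner 1.9 times as fast as starting material does in the flask at 0.0372 d, and at the top the flask keeps 42.9% of its partner charge. The partner yield of the flask comes to 0.587 /M against the 0.543 /M carried, and for the neighbour flask with 0.088 M of partner the carried figure gives 4.78% where 5.52% stands.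

All runs were computed on assumed constants; scatter was added.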